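**Plan**

- Cuts: (i) the C8–C1'' prenyl bond, by a retro-[3,3] shift back to an O7–C(CH3)2CH=CH2 ether; (ii) the C2'(OH)–C3'(=CH2) unit on C6, back to the C2'–C3' epoxide and then to a C6 prenyl group; (iii) C6–C1', back to C6–I. The three rings are bought intact as genistein.
- Forward: genistein → 7,4'-disilyl ether → C6 iodide (ortho to the chelated 5-OH) → C6 prenyl → (R)-epoxide → (R)-allylic alcohol → free triol → 7-O-(1,1-dimethylallyl) ether → C8 prenyl by an O7→C8 [3,3] shift.
- Stereochemistry: the single stereocentre C2' is set by Shi epoxidation of the only trisubstituted alkene present at that stage; its C–O bond is never broken afterwards.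
- Idea: the two C5 units are never two prenyl groups at the same time, so no reagent has to choose between the C6 and C8 chains. The second prenyl enters last, through oxygen, on the unprotected polyphenol.
- Enabling feature: in ring A, O7 (the most acidic phenol, para to the C4a–C4=O acyl group) lies between C6, by then blocked by the hydroxy chain, and C8, the only free ring carbon. O5–H is silenced by its hydrogen bond to C4=O.

Key step: step 8

Remark on the chemistry: the 5-OH, hydrogen-bonded to C4=O, is assumed not to be silylated, allylated or to open the epoxide under the mild conditions used; carbonate 12 is taken as a purchased reagent (otherwise one step from 2-methylbut-3-en-2-ol and Boc2O).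

**Route**

Step 1
Reactants: 1 genistein; 2 chlorotriisopropylsilane
Product: 3 5-hydroxy-7-(triisopropylsilyloxy)-3-[4-(triisopropylsilyloxy)phenyl]-4H-chromen-4-one
Conditions: TIPSCl (2.3 equiv), imidazole, DMF, 0 °C to rt
Reagents that add atoms: chlorotriisopropylsilane, CC(C)[Si](Cl)(C(C)C)C(C)C
Why: Imidazole-mediated silyl ether formation at the two free phenols O7 and O4'; the chelated 5-OH should stay free and is kept as the directing group for step 2.

Step 2
Reactants: 3 bis-silyl ether; 4 benzyltrimethylammonium dichloroiodate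
Product: 5 5-hydroxy-6-iodo-7-(triisopropylsilyloxy)-3-[4-(triisopropylsilyloxy)phenyl]-4H-chromen-4-one
Conditions: BnMe3N·ICl2 (1.05 equiv), CaCO3, CH2Cl2–MeOH, rt, dark
Reagents that add atoms: benzyltrimethylammonium dichloroiodate, C[N+](C)(C)Cc1ccccc1.Cl[I-]Cl
Why: Electrophilic aromatic iodination of the phloroglucinol-type ring A; with a free chelated 5-OH and an O7 ether, this reagent system is known to iodinate 5-hydroxy-7-alkoxy(iso)flavones ortho to the free phenol, that is at C6 and not at C8.

Step 3
Reactants: 5 C6 iodide; 6 tributyl(3-methylbut-2-en-1-yl)stannane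
Product: 7 5-hydroxy-6-(3-methylbut-2-en-1-yl)-7-(triisopropylsilyloxy)-3-[4-(triisopropylsilyloxy)phenyl]-4H-chromen-4-one
Conditions: 6 (1.5 equiv), Pd(PPh3)4 (10 mol %), DMF, 90 °C
Reagents that add atoms: tributyl(3-methylbut-2-en-1-yl)stannane, CCCC[Sn](CCCC)(CCCC)CC=C(C)C
Why: Stille cross-coupling at the C6–I bond, in which reductive elimination at the unhindered CH2 terminus of the prenyl group should give the linear 3-methylbut-2-enyl product under neutral conditions that tolerate the free 5-OH and the silyl ethers.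

Step 4
Reactants: 7 C6-prenyl compound; 8 potassium peroxymonosulfate (Oxone)
Product: 9 6-{[(2R)-3,3-dimethyloxiran-2-yl]methyl}-5-hydroxy-7-(triisopropylsilyloxy)-3-[4-(triisopropylsilyloxy)phenyl]-4H-chromen-4-one
Conditions: D-fructose-derived Shi ketone (1 equiv), Oxone, KHCO3, Bu4NHSO4 (cat.), MeCN–dimethoxymethane–aq. Na2EDTA, 0 °C, pH about 8
Reagents that add atoms: potassium peroxymonosulfate (active component of Oxone), [K+].[O-]S(=O)(=O)OO
Why: Shi asymmetric epoxidation by the chiral dioxirane through a spiro transition state; C2'=C3' is the only trisubstituted alkene in 7, the facial preference known for R–CH2–CH=C(CH3)2 olefins with the D-fructose-derived ketone makes C2' R, and the near-neutral pH keeps the chelated 5-OH un-ionised so that it should not open the epoxide.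

Step 5
Reactants: 9 (R)-epoxide
Product: 10 5-hydroxy-6-[(2R)-2-hydroxy-3-methylbut-3-en-1-yl]-7-(triisopropylsilyloxy)-3-[4-(triisopropylsilyloxy)phenyl]-4H-chromen-4-one
Conditions: Cp2TiCl2 (2.2 equiv), Mn dust, THF, rt; then 1 M aq. HCl, 0 °C
Reagents that add atoms: none
Why: Titanocene(III)-mediated radical isomerisation of a trisubstituted epoxide to the exo-methylene allylic alcohol by homolysis of the tertiary C3'–O bond and loss of a hydrogen from a C3' methyl group; the C2'–O bond is untouched, so the R configuration is retained.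

Step 6
Reactants: 10 bis-silylated allylic alcohol
Product: 11 5,7-dihydroxy-6-[(2R)-2-hydroxy-3-methylbut-3-en-1-yl]-3-(4-hydroxyphenyl)-4H-chromen-4-one
Conditions: Bu4NF–AcOH (1:1, 2.5 equiv), THF, 0 °C
Reagents that add atoms: none
Why: Fluoride-induced cleavage of the two aryl silyl ethers, buffered with acetic acid so that neither base nor acid can cyclise the 5-OH or 7-OH onto the allylic alcohol chain.

Step 7
Reactants: 11 triol; 12 tert-butyl 2-methylbut-3-en-2-yl carbonate
Product: 13 5-hydroxy-6-[(2R)-2-hydroxy-3-methylbut-3-en-1-yl]-3-(4-hydroxyphenyl)-7-[(2-methylbut-3-en-2-yl)oxy]-4H-chromen-4-one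
Conditions: 12 (1.1 equiv), Pd(PPh3)4 (5 mol %), THF, 0 °C
Reagents that add atoms: tert-butyl 2-methylbut-3-en-2-yl carbonate, C=CC(C)(C)OC(=O)OC(C)(C)C
Why: Tsuji–Trost O-allylation with decarboxylative activation of 12; the most acidic phenol O7–H is deprotonated first and its phenoxide attacks the more substituted allyl terminus under kinetic control at 0 °C, as known for the reverse prenylation of phenols, so one equivalent of 12 should etherify O7 only.

Step 8
Reactants: 13 7-O-(1,1-dimethylallyl) ether
Product: 15 CNP0105386.1 (5,7-dihydroxy-6-[(2R)-2-hydroxy-3-methylbut-3-en-1-yl]-3-(4-hydroxyphenyl)-8-(3-methylbut-2-en-1-yl)-4H-chromen-4-one), via C8-prenyl cyclohexa-2,4-dienone 14 (not isolated)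
Conditions: toluene, 2,6-lutidine (1 equiv), 110 °C, sealed tube, argon
Reagents that add atoms: none
Why: Heating 13 should trigger a concerted, suprafacial [3,3]-sigmatropic shift (aromatic ortho-Claisen rearrangement) through a chair-like transition state in which the O7–C(CH3)2 bond breaks while the vinyl CH2 terminus bonds to C8, giving dienone 14, which enolises at once to the 7-phenol 15. The closest known reaction type is the thermal rearrangement of 1,1-dimethylallyl aryl ethers of 7-hydroxychromones and coumarins to ortho-prenyl phenols, which is easy because the tertiary C–O bond is weak and the new bond is made to an unhindered CH2. No ring is closed and no stereocentre is created; the C2' carbinol is a spectator and C8 becomes sp2 again on tautomerisation. The selectivity needed is C8 over C6: C6 already carries the hydroxy chain, so a shift to C6 could only give a blocked dienone that returns by the reverse [3,3] shift, whereas the C8 dienone has a hydrogen to lose and drains the equilibrium. Ionic loss of the allyl group is held back by the neutral, lutidine-buffered medium. Because the step is intramolecular and neutral it can be run on the unprotected triol, so the last C–C bond is formed with no protecting group left to remove.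

**Compound list**

1 | genistein, 5,7-dihydroxy-3-(4-hydroxyphenyl)-4H-chromen-4-one | c1c(O)cc2occ(-c3ccc(O)cc3)c(=O)c2c1O | starting material
2 | chlorotriisopropylsilane | CC(C)[Si](Cl)(C(C)C)C(C)C | starting material
3 | 5-hydroxy-7-(triisopropylsilyloxy)-3-[4-(triisopropylsilyloxy)phenyl]-4H-chromen-4-one | c1c(O[Si](C(C)C)(C(C)C)C(C)C)cc2occ(-c3ccc(O[Si](C(C)C)(C(C)C)C(C)C)cc3)c(=O)c2c1O | intermediate
4 | benzyltrimethylammonium dichloroiodate | C[N+](C)(C)Cc1ccccc1.Cl[I-]Cl | starting material
5 | 5-hydroxy-6-iodo-7-(triisopropylsilyloxy)-3-[4-(triisopropylsilyloxy)phenyl]-4H-chromen-4-one | Ic1c(O[Si](C(C)C)(C(C)C)C(C)C)cc2occ(-c3ccc(O[Si](C(C)C)(C(C)C)C(C)C)cc3)c(=O)c2c1O | intermediate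
6 | tributyl(3-methylbut-2-en-1-yl)stannane | CCCC[Sn](CCCC)(CCCC)CC=C(C)C | starting material
7 | 5-hydroxy-6-(3-methylbut-2-en-1-yl)-7-(triisopropylsilyloxy)-3-[4-(triisopropylsilyloxy)phenyl]-4H-chromen-4-one | CC(C)=CCc1c(O[Si](C(C)C)(C(C)C)C(C)C)cc2occ(-c3ccc(O[Si](C(C)C)(C(C)C)C(C)C)cc3)c(=O)c2c1O | intermediate
8 | potassium peroxymonosulfate (active component of Oxone) | [K+].[O-]S(=O)(=O)OO | starting material
9 | 6-{[(2R)-3,3-dimethyloxiran-2-yl]methyl}-5-hydroxy-7-(triisopropylsilyloxy)-3-[4-(triisopropylsilyloxy)phenyl]-4H-chromen-4-one | CC1(C)O[C@@H]1Cc1c(O[Si](C(C)C)(C(C)C)C(C)C)cc2occ(-c3ccc(O[Si](C(C)C)(C(C)C)C(C)C)cc3)c(=O)c2c1O | intermediate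
10 | 5-hydroxy-6-[(2R)-2-hydroxy-3-methylbut-3-en-1-yl]-7-(triisopropylsilyloxy)-3-[4-(triisopropylsilyloxy)phenyl]-4H-chromen-4-one | C=C(C)[C@H](O)Cc1c(O[Si](C(C)C)(C(C)C)C(C)C)cc2occ(-c3ccc(O[Si](C(C)C)(C(C)C)C(C)C)cc3)c(=O)c2c1O | intermediate
11 | 5,7-dihydroxy-6-[(2R)-2-hydroxy-3-methylbut-3-en-1-yl]-3-(4-hydroxyphenyl)-4H-chromen-4-one | C=C(C)[C@H](O)Cc1c(O)cc2occ(-c3ccc(O)cc3)c(=O)c2c1O | intermediate
12 | tert-butyl 2-methylbut-3-en-2-yl carbonate | C=CC(C)(C)OC(=O)OC(C)(C)C | starting material
13 | 5-hydroxy-6-[(2R)-2-hydroxy-3-methylbut-3-en-1-yl]-3-(4-hydroxyphenyl)-7-[(2-methylbut-3-en-2-yl)oxy]-4H-chromen-4-one | C=C(C)[C@H](O)Cc1c(OC(C)(C)C=C)cc2occ(-c3ccc(O)cc3)c(=O)c2c1O | intermediate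
14 | C8-prenyl cyclohexa-2,4-dienone (C7 ketone, C8 sp3 with H and prenyl, C5 enol; not isolated) | C=C(C)[C@H](O)CC1=C(O)C2=C(OC=C(c3ccc(O)cc3)C2=O)C(CC=C(C)C)C1=O | intermediate
15 | CNP0105386.1, 5,7-dihydroxy-6-[(2R)-2-hydroxy-3-methylbut-3-en-1-yl]-3-(4-hydroxyphenyl)-8-(3-methylbut-2-en-1-yl)-4H-chromen-4-one | C=C(C)[C@H](O)Cc1c(O)c(CC=C(C)C)c2occ(-c3ccc(O)cc3)c(=O)c2c1O | target

**Step count and risks**

Total step count: 8. Longest linear sequence: 8 steps from genistein.

Steps most likely to fail:

1. Step 7. The π-allyl palladium unit may equilibrate the kinetic tertiary ether to the linear O-prenyl ether, may also etherify O4', or may deliver the allyl group to carbon.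
Fallback (sets out from 10, comes back at 15): the second prenyl is brought in through O5 instead of O7. Compound 10, in which only the 5-OH is free, is alkylated with prenyl bromide and K2CO3 in acetone to the 5-O-prenyl ether F1. Eu(fod)3 (10 mol %) in CHCl3 at 60 °C then binds the O5/C4=O site and should start a para-Claisen–Cope sequence. The first [3,3] shift goes to the occupied C6 and gives the C6-quaternary cyclohexa-2,4-dienone F2 (not isolated), which cannot enolise. A second [3,3] (Cope) shift carries the group on to C8 as a normal prenyl group, giving the cyclohexa-2,5-dienone F3 (not isolated). Tautomerisation gives the 8-prenyl bis-silyl ether F4. Bu4NF–AcOH in THF then frees the two phenols and gives 15.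

2. Step 5. The radical pathway may end in hydrogen-atom transfer to C3' (over-reduction to the saturated alcohol), in deoxygenation back to the alkene, or the neighbouring 5-OH may open the epoxide during the reaction.
Fallback (sets out from 7, comes back at 10): the oxygen is put on C2' without an epoxide and the configuration is set by reduction. A Schenck ene reaction of 7 (O2, tetraphenylporphyrin, visible light, CH2Cl2, −20 °C) should give the racemic secondary allylic hydroperoxide F5, with the tertiary regioisomer to be separated later. PPh3 in the same flask reduces it to the racemic allylic alcohol F6. Dess–Martin oxidation (NaHCO3, CH2Cl2) gives the isopropenyl ketone F7. CBS reduction with the (S)-methyl-oxazaborolidine and catecholborane in toluene at −78 °C, with the isopropenyl group acting as the larger substituent, should give the (R)-alcohol 10.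

3. Step 3. Oxidative addition and transmetalation at C6, flanked by OH and OSi(iPr)3, may be slow, so that protodeiodination or coupling through the tertiary allyl terminus competes; a wrong site of iodination in step 2 would show up here as well.
Fallback (sets out from 3, comes back at 7; it bypasses steps 2 and 3): the prenyl group is brought to C6 through O5. A Mitsunobu reaction of 3 with 3-methylbut-2-en-1-ol, PPh3 and DIAD in THF gives the 5-O-prenyl ether F8. An acid-clay-promoted [1,3] O-to-C prenyl shift (montmorillonite K10 or Florisil, CH2Cl2, 0 °C to rt), a contact-ion-pair process known for aryl prenyl ethers, should then move the prenyl group to the ortho carbon C6 and give 7.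

Further compounds
F1 | step 7 | 5-O-prenyl ether of 10, 6-[(2R)-2-hydroxy-3-methylbut-3-en-1-yl]-5-[(3-methylbut-2-en-1-yl)oxy]-7-(triisopropylsilyloxy)-3-[4-(triisopropylsilyloxy)phenyl]-4H-chromen-4-one | C=C(C)[C@H](O)Cc1c(O[Si](C(C)C)(C(C)C)C(C)C)cc2occ(-c3ccc(O[Si](C(C)C)(C(C)C)C(C)C)cc3)c(=O)c2c1OCC=C(C)C
F2 | step 7 | C6-quaternary cyclohexa-2,4-dienone carrying the hydroxy chain and a 2-methylbut-3-en-2-yl group on C6 (not isolated) | C=C(C)[C@H](O)CC1(C(C)(C)C=C)C(O[Si](C(C)C)(C(C)C)C(C)C)=CC2=C(C1=O)C(=O)C(c1ccc(O[Si](C(C)C)(C(C)C)C(C)C)cc1)=CO2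
F3 | step 7 | C8-prenyl cyclohexa-2,5-dienone with C5 ketone (not isolated) | C=C(C)[C@H](O)CC1=C(O[Si](C(C)C)(C(C)C)C(C)C)C(CC=C(C)C)C2=C(C1=O)C(=O)C(c1ccc(O[Si](C(C)C)(C(C)C)C(C)C)cc1)=CO2
F4 | step 7 | 5-hydroxy-6-[(2R)-2-hydroxy-3-methylbut-3-en-1-yl]-8-(3-methylbut-2-en-1-yl)-7-(triisopropylsilyloxy)-3-[4-(triisopropylsilyloxy)phenyl]-4H-chromen-4-one | C=C(C)[C@H](O)Cc1c(O[Si](C(C)C)(C(C)C)C(C)C)c(CC=C(C)C)c2occ(-c3ccc(O[Si](C(C)C)(C(C)C)C(C)C)cc3)c(=O)c2c1O
F5 | step 5 | racemic 6-(2-hydroperoxy-3-methylbut-3-en-1-yl)-5-hydroxy-7-(triisopropylsilyloxy)-3-[4-(triisopropylsilyloxy)phenyl]-4H-chromen-4-one | C=C(C)C(OO)Cc1c(O[Si](C(C)C)(C(C)C)C(C)C)cc2occ(-c3ccc(O[Si](C(C)C)(C(C)C)C(C)C)cc3)c(=O)c2c1O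
F6 | step 5 | racemic 5-hydroxy-6-(2-hydroxy-3-methylbut-3-en-1-yl)-7-(triisopropylsilyloxy)-3-[4-(triisopropylsilyloxy)phenyl]-4H-chromen-4-one | C=C(C)C(O)Cc1c(O[Si](C(C)C)(C(C)C)C(C)C)cc2occ(-c3ccc(O[Si](C(C)C)(C(C)C)C(C)C)cc3)c(=O)c2c1O
F7 | step 5 | 5-hydroxy-6-(3-methyl-2-oxobut-3-en-1-yl)-7-(triisopropylsilyloxy)-3-[4-(triisopropylsilyloxy)phenyl]-4H-chromen-4-one | C=C(C)C(=O)Cc1c(O[Si](C(C)C)(C(C)C)C(C)C)cc2occ(-c3ccc(O[Si](C(C)C)(C(C)C)C(C)C)cc3)c(=O)c2c1O
F8 | step 3 | 5-[(3-methylbut-2-en-1-yl)oxy]-7-(triisopropylsilyloxy)-3-[4-(triisopropylsilyloxy)phenyl]-4H-chromen-4-one | c1c(O[Si](C(C)C)(C(C)C)C(C)C)cc2occ(-c3ccc(O[Si](C(C)C)(C(C)C)C(C)C)cc3)c(=O)c2c1OCC=C(C)C
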